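**Plan**
- Ring numbering used here: C1 (C=O next to the hexadecyl carbon), C2 (C–OH), C3 (C–H), C4 (C=O), C5 (C–OH), C6 (C–hexadecyl). The retrosynthesis first masks two of the ring oxygens as enol ethers, then cuts the ring at C1–C2 and C5–C6.
- The cuts give the two-carbon unit C6–C1 as an ynol ether (1-ethoxyoctadec-1-yne, with C1 carrying the ethoxy group). The four-carbon unit C2–C3–C4–C5 is a diacyl cobaltacycle made by C–C activation of isopropyl semisquarate (C2 and C5 are its acyl carbons, C4 carries O-i-Pr).
- Enabling feature: C2 and C5 stand para across the six-membered ring and, with C3 and C4 between them, are the four carbons of a strained cyclobutene-1,2-dione. C6–C1 is an alkyne that already carries the oxygen of C1, so the quinone forms without a redox step.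
- Forward order: the chain is joined to the two-carbon unit first (acetylide alkylation), cobalt is inserted into the four-membered ring, and the only ring of the target arises in the alkyne-insertion step; hydrolysis finishes.
- Stereochemistry: the target has no stereocenter and no stereogenic double bond; the only selectivity to control is the 2,5- versus 2,6-placement of the oxygens, set in the key step.

Key step: step 4

Remark: the two ways of placing the enol protons on the 3-alkyl-2,5-dihydroxy-1,4-benzoquinone core (O–H on O2 and O5, or on O1 and O4) are one and the same compound, interconverted by a degenerate proton shift between neighbouring oxygens. The hydrolysis in step 5 therefore delivers the structure as drawn, although C1 enters as the ethoxy-bearing alkyne carbon. In the SMILES of the cobalt complexes, dative bonds are written as charge-separated single bonds.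

**Step 1**
Reactants: 1 diisopropyl squarate (3,4-diisopropoxycyclobut-3-ene-1,2-dione)
Product: 3 isopropyl semisquarate (3-isopropoxycyclobut-3-ene-1,2-dione), via 4-hydroxy-2,3-diisopropoxycyclobut-2-en-1-one 2 (not isolated)
Conditions: LiAlH(O-t-Bu)3, THF, −78 → −20 °C, aq HCl work-up; then conc. HCl (cat.), CH2Cl2, rt
Reagents that add atoms: water, O
Why: The hindered hydride should add once to a squarate carbonyl (1,2-reduction, giving racemic carbinol 2 whose stereocenter is lost again), and acid then ionises the allylic hydroxyl to an alkoxy-stabilised cation that water captures at the isopropoxy-bearing carbon with loss of isopropanol (net 1,3-carbonyl transposition of a vinylogous ester), the standard access to semisquaric esters.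

**Step 2**
Reactants: 4 ethoxyacetylene, 5 1-iodohexadecane
Product: 7 1-ethoxyoctadec-1-yne, via lithium ethoxyacetylide 6 (not isolated)
Conditions: n-BuLi, THF, −78 °C; then 5, HMPA, −78 °C → rt
Reagents that add atoms: none
Why: Deprotonation of the terminal alkyne and SN2 C-alkylation of the acetylide by the primary iodide in the presence of HMPA should give the internal ynol ether, which is kept cold and acid-free because ethyl ynol ethers hydrate easily and lose ethylene by a retro-ene reaction on strong heating.

**Step 3**
Reactants: 3 isopropyl semisquarate
Product: 9 chloro(dimethylglyoxime)(2-isopropoxymaleoyl)(pyridine)cobalt, via chloro(2-isopropoxymaleoyl)bis(triphenylphosphine)cobalt 8 (not isolated)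
Conditions: ClCo(PPh3)3, PhH, rt; then dimethylglyoxime, pyridine, rt
Reagents that add atoms: chlorotris(triphenylphosphine)cobalt, Cl[Co-3]([P+](c1ccccc1)(c1ccccc1)c1ccccc1)([P+](c1ccccc1)(c1ccccc1)c1ccccc1)[P+](c1ccccc1)(c1ccccc1)c1ccccc1; dimethylglyoxime, CC(=NO)C(C)=NO; pyridine, c1ccncc1
Why: Oxidative addition of monovalent cobalt into the strained bond joining the two carbonyl carbons (C–C activation of a cyclobutenedione) should give the five-membered trivalent-cobalt diacyl metallacycle 8, and exchange of both phosphines for the chelating dioxime and pyridine should convert it into the air-stable 18-electron complex 9, the form of maleoylcobalt that reacts with alkynes under mild conditions.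

**Step 4**
Reactants: 9 chloro(dimethylglyoxime)(2-isopropoxymaleoyl)(pyridine)cobalt, 7 1-ethoxyoctadec-1-yne
Product: 10 2-ethoxy-3-hexadecyl-5-isopropoxy-1,4-benzoquinone
Conditions: 7 (2 equiv), ClCH2CH2Cl, 70 °C, N2; then air
Reagents that add atoms: none
Why: Thermal loss of pyridine from the trivalent-cobalt diacyl metallacycle 9 should open a site for the ynol ether, which inserts into one Co–acyl bond and then undergoes C–C reductive elimination with the second acyl, so that the alkyne is stitched between the two acyl carbons (bonds C5–C6 and C1–C2 formed in one operation) and the quinone is released as cobalt falls to monovalent cobalt. The closest known reaction type is the maleoylcobalt–alkyne quinone annulation, a formal [4+2] in which the four-carbon diacyl unit comes from C–C activation of a cyclobutenedione. The six-membered ring is closed by reductive elimination from a seven-membered cobaltacycle (not a pericyclic closure) and arrives directly at the quinone oxidation level. No stereocenter is formed. The step needs head-to-tail regioselectivity, with the hexadecyl-bearing alkyne carbon C6 bonded to the acyl carbon C5 next to C–O-i-Pr and the ethoxy-bearing carbon C1 bonded to the acyl carbon C2 next to C–H, which gives the 2,5- and not the 2,6-dioxygenated quinone. This should be secured by polarity matching, since the nucleophilic β-carbon C6 of the ynol ether pairs with the more electrophilic cross-conjugated acyl C5 while the vinylogous-ester acyl C2 (conjugated to O-i-Pr through C3=C4, oxycarbene-like and a poor migrating group) stays on cobalt until the ring-closing elimination; the acid-free medium below 80 °C keeps the ynol ether from hydration and retro-ene cleavage.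

**Step 5**
Reactants: 10 2-ethoxy-3-hexadecyl-5-isopropoxy-1,4-benzoquinone
Product: 11 3-hexadecyl-2,5-dihydroxy-1,4-benzoquinone
Conditions: 70% aq HClO4, 1,4-dioxane, rt
Reagents that add atoms: water, O
Why: Both alkoxy groups sit β to a quinone carbonyl (vinylogous esters), so acid-catalysed conjugate addition of water and loss of ethanol and isopropanol (addition–elimination hydrolysis) should unmask the two enolic hydroxyls and give the target.

**Compound list**
1 | diisopropyl squarate (3,4-diisopropoxycyclobut-3-ene-1,2-dione) | CC(C)OC1=C(OC(C)C)C(=O)C1=O | starting material
2 | 4-hydroxy-2,3-diisopropoxycyclobut-2-en-1-one (racemic) | CC(C)OC1=C(OC(C)C)C(O)C1=O | intermediate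
3 | isopropyl semisquarate (3-isopropoxycyclobut-3-ene-1,2-dione) | CC(C)OC1=CC(=O)C1=O | intermediate
4 | ethoxyacetylene (ethoxyethyne) | C#COCC | starting material
5 | 1-iodohexadecane | CCCCCCCCCCCCCCCCI | starting material
6 | lithium ethoxyacetylide | [Li]C#COCC | intermediate
7 | 1-ethoxyoctadec-1-yne | CCCCCCCCCCCCCCCCC#COCC | intermediate
8 | chloro(2-isopropoxymaleoyl)bis(triphenylphosphine)cobalt (five-membered cobaltacycle Co–C(=O)–C(O-i-Pr)=CH–C(=O)–, trivalent cobalt) | CC(C)OC1=CC(=O)[Co-2](Cl)([P+](c2ccccc2)(c2ccccc2)c2ccccc2)([P+](c2ccccc2)(c2ccccc2)c2ccccc2)C1=O | intermediate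
9 | chloro(dimethylglyoxime)(2-isopropoxymaleoyl)(pyridine)cobalt (same cobaltacycle, N,N-chelating dioxime, trivalent cobalt) | CC(C)OC1=CC(=O)[Co-3]2(Cl)([n+]3ccccc3)([N+](O)=C(C)C(C)=[N+]2O)C1=O | intermediate
10 | 2-ethoxy-3-hexadecyl-5-isopropoxy-1,4-benzoquinone | CCCCCCCCCCCCCCCCC1=C(OCC)C(=O)C=C(OC(C)C)C1=O | intermediate
11 | 3-hexadecyl-2,5-dihydroxy-1,4-benzoquinone | CCCCCCCCCCCCCCCCC1=C(O)C(=O)C=C(O)C1=O | target

**Totals**
Total step count: 5. Longest linear sequence: 4 steps (steps 1, 3, 4, 5); step 2 is a one-step side branch that joins at step 4.

**Steps most likely to fail**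

1. Step 4. The alkyne may insert with the opposite orientation, the hexadecyl-bearing carbon pairing with the vinylogous-ester acyl, which leads to the 2,6-dioxygenated quinone. This is a real uncertainty: an insertion that places the migrating acyl on the ethoxy-bearing carbon would predict that outcome, and a Lewis acid added to speed pyridine loss could bind the vinylogous-ester oxygen and erode the polarity bias. The electron-rich alkyne may also be consumed by cobalt-mediated oligomerisation.
 Fallback: leave ring construction and fix the oxygen pattern with an intact arene. It sets out from 5 and comes back to the route at 11. Commercial 1,2,4,5-tetramethoxybenzene is lithiated between two methoxy groups (n-BuLi, THF, 0 °C) and alkylated with 5 to give 3-hexadecyl-1,2,4,5-tetramethoxybenzene F1. Oxidative demethylation of F1 with (NH4)2Ce(NO3)6 in MeCN/H2O should give 3-hexadecyl-2,5-dimethoxy-1,4-benzoquinone F2, and hydrolysis of F2 under the conditions of step 5 returns to the route at 11.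

2. Step 2. The SN2 reaction of the weakly nucleophilic, thermally fragile alkoxyacetylide may be slow, allowing E2 elimination of the iodide and decomposition on warming; the product may also be lost by hydration during purification.
 Fallback: form the C–O bond of the ynol unit by oxidation instead of forming its C–C bond by alkylation. It sets out from 9, with a replacement alkyne partner made from commercial 1-octadecyne, and comes back to the route at 11. 1-Octadecyne is deprotonated (n-BuLi, THF, −78 °C) to lithium octadec-1-yn-1-ide F3, and F3 is oxidised in the same flask with t-BuOOLi to lithium octadec-1-yn-1-olate F4. O-Silylation of F4 with i-Pr3SiOTf should give triisopropyl(octadec-1-yn-1-yloxy)silane F5, a siloxyalkyne that cannot undergo the retro-ene reaction. F5 is used in place of 7 with 9 under the conditions of step 4 to give 3-hexadecyl-5-isopropoxy-2-(triisopropylsilyloxy)-1,4-benzoquinone F6, and acid hydrolysis of F6 as in step 5 returns to the route at 11.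

3. Step 3. Liberated triphenylphosphine or pyridine may attack the unsubstituted, highly electrophilic ring carbon of 3, or displace isopropoxide, instead of cobalt inserting into the C–C bond; the ligand exchange may also stall.
 Fallback: abandon the metallacycle and attach the chain to a preformed ring. It sets out from 5 and comes back to the route at 11. Kornblum oxidation of 5 (DMSO, NaHCO3, 110 °C) gives hexadecanal F7. Three-component reductive alkylation of commercial 2,5-dihydroxy-1,4-benzoquinone with F7 and diethyl 2,6-dimethyl-1,4-dihydropyridine-3,5-dicarboxylate under proline catalysis (Knoevenagel condensation, then transfer hydrogenation of the quinone methide) should give 11 directly, where it rejoins the route.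

**Further compounds**
F1 | step 4 | 3-hexadecyl-1,2,4,5-tetramethoxybenzene | CCCCCCCCCCCCCCCCc1c(OC)c(OC)cc(OC)c1OC
F2 | step 4 | 3-hexadecyl-2,5-dimethoxy-1,4-benzoquinone | CCCCCCCCCCCCCCCCC1=C(OC)C(=O)C=C(OC)C1=O
F3 | step 2 | lithium octadec-1-yn-1-ide | CCCCCCCCCCCCCCCCC#C[Li]
F4 | step 2 | lithium octadec-1-yn-1-olate | CCCCCCCCCCCCCCCCC#CO[Li]
F5 | step 2 | triisopropyl(octadec-1-yn-1-yloxy)silane | CCCCCCCCCCCCCCCCC#CO[Si](C(C)C)(C(C)C)C(C)C
F6 | step 2 | 3-hexadecyl-5-isopropoxy-2-(triisopropylsilyloxy)-1,4-benzoquinone | CCCCCCCCCCCCCCCCC1=C(O[Si](C(C)C)(C(C)C)C(C)C)C(=O)C=C(OC(C)C)C1=O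
F7 | step 3 | hexadecanal | CCCCCCCCCCCCCCCC=O
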